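**Assumption:** germacrane numbering is used throughout (ring C1–C10, lactone carbons C11–C13, C14 = CO2H, C15 = 4‑CH3, side‑chain atoms primed), and compounds 1, 2, 5, 7, 15, 16, 18 and 22 are taken as commercial. The route is a design proposal; no step has been run.

## Retrosynthetic overview

1. Target ⇐ TMSE‑ester cleavage ⇐ ring‑closing metathesis forming the ring‑cis C1=C10 enoate (10‑membered ring closed last).
2. RCM diene ⇐ C8–O esterification with (2R,3R)‑epoxyangelic acid (Shi epoxidation of angelyl alcohol) + indium Barbier γ‑acetoxy‑2‑carboxyallylation of a C8 aldehyde (C8–C9 bond, delivers C9–OAc and the C10 acrylate).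
3. C8 aldehyde ⇐ Shi cis‑olefin epoxidation (2,3‑epoxide) ⇐ OH‑directed epoxidation (4,5‑epoxide) and lactonisation of a 6,7‑anti homoallylic alcohol.
4. That alcohol ⇐ chiral Brønsted‑acid‑catalysed allylboration (C6–C7 bond, first stereocentres) of an achiral (Z)‑enynal with a (Z)‑2‑carbomethoxy allylboronate.
5. Ring order: γ‑lactone and 4,5‑epoxide → 2,3‑epoxide → (side‑chain epoxide made separately) → 10‑membered carbocycle.

## Route

**Step 1**
Reactants: 1, (Z)‑3‑methylpent‑2‑en‑4‑yn‑1‑ol; 2, bromoethene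
Product: 3, (2Z)‑3‑methylhepta‑2,6‑dien‑4‑yn‑1‑ol
Conditions: Pd(PPh3)4 (3 mol%), CuI (6 mol%), iPr2NH, THF, 0 °C → rt
Reagents that add atoms: none (2 is a reactant)
Why: Sonogashira coupling of the terminal alkyne with a vinyl halide; the Z‑trisubstituted alkene (future cis‑4,5‑epoxide) is untouched.

**Step 2**
Reactants: 3
Product: 4, (2Z)‑3‑methylhepta‑2,6‑dien‑4‑ynal
Conditions: MnO2, CH2Cl2, rt, dark
Reagents that add atoms: none
Why: Neutral allylic MnO2 oxidation keeps the Z‑enal, and keeping C2≡C3 as an alkyne at this stage avoids the oxa‑6π cyclisation a (Z,Z)‑dienal would undergo.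

**Step 3**
Reactants: 5, tert‑butyldimethyl(prop‑2‑yn‑1‑yloxy)silane
Product: 6, methyl 4‑[(tert‑butyldimethylsilyl)oxy]but‑2‑ynoate
Conditions: n‑BuLi, THF, −78 °C; ClCO2Me, −78 → 0 °C
Reagents that add atoms: methyl chloroformate, COC(=O)Cl
Why: Standard C‑acylation of a lithium acetylide.

**Step 4**
Reactants: 6; 7, 2‑(iodomethyl)‑4,4,5,5‑tetramethyl‑1,3,2‑dioxaborolane
Product: 8, methyl (2Z)‑4‑[(tert‑butyldimethylsilyl)oxy]‑2‑[(pinacolboryl)methyl]but‑2‑enoate (CH2OTBS cis to CO2Me, trans to CH2B)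
Conditions: DIBAL‑H, HMPA, THF, 0 °C; then 7, 0 °C → rt
Reagents that add atoms: none (hydride only; 7 is a reactant)
Why: Conjugate syn‑hydroalumination of the ynoate places H and Al cis, and C‑alkylation of the α‑alumino enoate by the iodomethylboronate with retention fixes the (Z)‑geometry needed for an anti allylboration.

**Step 5**
Reactants: 4; 8
Product: 9, methyl (3R,4R,5Z)‑3‑{[(tert‑butyldimethylsilyl)oxy]methyl}‑4‑hydroxy‑6‑methyl‑2‑methylidenedeca‑5,9‑dien‑7‑ynoate (germacrane C7 and C6; 6,7‑anti)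
Conditions: (S)‑3,3′‑bis(2,4,6‑iPr3C6H2)‑BINOL N‑triflylphosphoramide (10 mol%), 4 Å MS, toluene, −40 °C; cold aq. NaHCO3 quench
Reagents that add atoms: none
Why: Proposed new method: enantioselective allylboration of an aldehyde with an ester‑deactivated (2‑alkoxycarbonyl) allyl pinacolboronate under a strong chiral Brønsted acid; the acid protonates/H‑bonds a boronate oxygen (the activation known for triflic‑acid‑accelerated additions of this boronate class) while its phosphoryl oxygen holds the formyl C–H (the organisation known for BINOL‑phosphoric‑acid allylboration with simple allyl‑Bpin), so C6–C7 forms through a closed chair in the chiral pocket: the (S)‑acid is chosen by analogy to direct attack to the aldehyde Si face (sets C6; to be confirmed, otherwise use the (R)‑acid), and the γ‑CH2OTBS group, trans to CH2B, sits equatorial (sets C7, 6,7‑anti = trans‑lactone relationship); closest known reactions are chiral phosphoric‑acid allyl/crotylboration and achiral Brønsted‑acid‑catalysed allylboration of 2‑alkoxycarbonyl allylboronates.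

**Step 6**
Reactants: 9
Product: 10, methyl (3R,4R,5Z,7Z)‑3‑{[(tert‑butyldimethylsilyl)oxy]methyl}‑4‑hydroxy‑6‑methyl‑2‑methylidenedeca‑5,7,9‑trienoate
Conditions: Zn(Cu/Ag), MeOH/H2O (1:1), 35 °C
Reagents that add atoms: none
Why: Boland reduction semi‑reduces only the conjugated alkyne, cis‑selectively (C2=C3 Z), and spares the acrylate and other alkenes.

**Step 7**
Reactants: 10
Product: 11, (4R,5S)‑4‑{[(tert‑butyldimethylsilyl)oxy]methyl}‑5‑{(2R,3S)‑3‑[(1Z)‑buta‑1,3‑dien‑1‑yl]‑3‑methyloxiran‑2‑yl}‑3‑methylidenedihydrofuran‑2(3H)‑one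
Conditions: DMDO, CH2Cl2, −20 °C; then DBU (0.2 equiv), 0 °C → rt (−MeOH)
Reagents that add atoms: dimethyldioxirane, CC1(C)OO1
Why: Hydroxyl‑directed (Henbest‑type) epoxidation: the cis C3 substituent forces C6–H to eclipse the alkene (A1,3 strain), so the H‑bonded oxidant attacks C4=C5 syn to OH (5,6‑threo, as in the target), the Z‑alkene gives the cis‑epoxide stereospecifically, and base then closes the γ‑lactone without acid that would open the dienyl epoxide.

**Step 8**
Reactants: 11
Product: 12, (4R,5S)‑4‑{[(tert‑butyldimethylsilyl)oxy]methyl}‑5‑[(2R,2′R,3R,3′R)‑3′‑ethenyl‑2‑methyl‑2,2′‑bioxiran‑3‑yl]‑3‑methylidenedihydrofuran‑2(3H)‑one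
Conditions: Shi cis‑olefin catalyst (D‑glucose‑derived N‑Boc oxazolidinone ketone, 25 mol%), Oxone, K2CO3, Bu4NHSO4, DME/DMM–aq. buffer (pH ≈ 10), −10 → 0 °C
Reagents that add atoms: potassium peroxymonosulfate (Oxone), OOS(=O)(=O)[O-].[K+]
Why: Shi epoxidation of a conjugated cis‑diene: the chiral dioxirane takes the internal cis C2=C3 over the terminal vinyl and the electron‑poor methylene lactone, and with the vinyl group as π‑director this catalyst enantiomer gives the (2R,3R) cis‑epoxide.

**Step 9**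
Reactants: 12
Product: 13, (4R,5S)‑5‑[(2R,2′R,3R,3′R)‑3′‑ethenyl‑2‑methyl‑2,2′‑bioxiran‑3‑yl]‑4‑(hydroxymethyl)‑3‑methylidenedihydrofuran‑2(3H)‑one
Conditions: HF·pyridine, pyridine/THF, 0 °C
Reagents that add atoms: none
Why: Buffered fluoride desilylation; non‑basic conditions avoid trans‑lactonisation of the freed C8–OH onto C12.

**Step 10**
Reactants: 13
Product: 14, (2S,3S)‑2‑[(2R,2′R,3R,3′R)‑3′‑ethenyl‑2‑methyl‑2,2′‑bioxiran‑3‑yl]‑4‑methylidene‑5‑oxotetrahydrofuran‑3‑carbaldehyde (C8 aldehyde)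
Conditions: Dess–Martin periodinane, NaHCO3, CH2Cl2, 0 °C; used crude at once
Reagents that add atoms: none
Why: Dess–Martin oxidation under buffered, base‑free conditions, needed because C7–H is now α to CHO and allylic and would epimerise or isomerise with base.

**Step 11**
Reactants: 15, 2‑(trimethylsilyl)ethanol; 16, propanoyl chloride
Product: 17, 2‑(trimethylsilyl)ethyl propanoate
Conditions: Et3N, DMAP (cat.), CH2Cl2, 0 °C
Reagents that add atoms: none
Why: Simple O‑acylation; installs the fluoride‑labile ester that will become C14.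

**Step 12**
Reactants: 17; 18, 2,2,2‑trifluoroethyl formate
Product: 19, 2‑(trimethylsilyl)ethyl (2E)‑3‑acetoxy‑2‑methylprop‑2‑enoate
Conditions: LDA, THF, −78 °C; 18; then Ac2O, −78 → 0 °C
Reagents that add atoms: acetic anhydride, CC(=O)OC(C)=O
Why: Claisen formylation of the ester enolate and O‑acetylation of the resulting formyl enolate gives the enol acetate (future C9–OAc).

**Step 13**
Reactants: 19
Product: 20, 2‑(trimethylsilyl)ethyl (2Z)‑3‑acetoxy‑2‑(bromomethyl)prop‑2‑enoate (OAc cis to CH2Br)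
Conditions: NBS, AIBN (cat.), PhCF3, 80 °C
Reagents that add atoms: N‑bromosuccinimide, O=C1CCC(=O)N1Br
Why: Wohl–Ziegler allylic bromination of the 2‑methyl group, as used for 3‑alkoxy‑2‑methylacrylates.

**Step 14**
Reactants: 14; 20
Product: 21, 2‑(trimethylsilyl)ethyl ester of the C8 alcohol: lactone core of 14 carrying at C7 the chain –C8H(OH)–C9H(OAc)–C10(=CH2)–CO2TMSE (8S,9S; 8,9‑syn)
Conditions: In powder, THF/H2O (3:1), rt
Reagents that add atoms: none
Why: Indium Barbier allylation with a 2‑(bromomethyl)acrylate: γ‑attack of the (Z)‑γ‑acetoxyallyl indium through a chair gives the 8,9‑syn (threo) hydroxy acetate, and Felkin–Anh addition at C8 (electron‑poor sp2 C11 antiperiplanar, helped by In chelation to the lactone oxygen) is expected to give the target C7/C8 relationship.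

**Step 15**
Reactants: 22, methyl angelate
Product: 23, (2Z)‑2‑methylbut‑2‑en‑1‑ol
Conditions: DIBAL‑H, Et2O, −78 → 0 °C
Reagents that add atoms: none
Why: 1,2‑Reduction of the enoate; Z geometry retained.

**Step 16**
Reactants: 23
Product: 24, [(2S,3R)‑2,3‑dimethyloxiran‑2‑yl]methanol
Conditions: Shi D‑fructose‑derived ketone (30 mol%), Oxone, K2CO3, Bu4NHSO4, MeCN/DMM–buffer (pH 10.5), 0 °C
Reagents that add atoms: potassium peroxymonosulfate (Oxone), OOS(=O)(=O)[O-].[K+]
Why: Shi epoxidation of a trisubstituted allylic alcohol; the spiro transition‑state model for this ketone predicts the face that gives the (2′R,3′R) epoxyangelate series, and the Z‑alkene gives the cis relationship stereospecifically.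

**Step 17**
Reactants: 24
Product: 25, (2R,3R)‑2,3‑dimethyloxirane‑2‑carboxylic acid (epoxyangelic acid)
Conditions: TEMPO (cat.), PhI(OAc)2, MeCN/H2O, 0 °C → rt
Reagents that add atoms: water, O
Why: TEMPO/hypervalent‑iodine oxidation of a primary alcohol to the acid under near‑neutral conditions that spare the epoxide.

**Step 18**
Reactants: 21; 25
Product: 26, RCM diene: 21 acylated at O8 with the (2R,3R)‑epoxyangeloyl group
Conditions: 25, 2,4,6‑Cl3C6H2COCl, Et3N, THF; then 21, DMAP, toluene, 0 °C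
Reagents that add atoms: none
Why: Yamaguchi esterification of the hindered C8–OH with the pre‑formed mixed anhydride, kept cold to limit O9→O8 acetyl migration.

**Step 19**
Reactants: 26
Product: 27, 2‑(trimethylsilyl)ethyl ester of the target (ring‑cis C1=C10)
Conditions: Hoveyda–Grubbs II (20 mol%), 1,4‑benzoquinone (cat.), toluene (1 mM), 80 °C (−C2H4)
Reagents that add atoms: none
Why: Ring‑closing metathesis initiating at the vinyl epoxide and closing on the C10 acrylate; the 10‑membered ring prefers the ring‑cis trisubstituted enoate, and closure onto the lactone methylene would need a bridgehead alkene.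

**Step 20**
Reactants: 27
Product: 28, target
Conditions: TASF, DMF, 0 °C; pH 5 buffer work‑up
Reagents that add atoms: none
Why: Fluoride‑triggered β‑elimination of the TMSE ester frees the C14 acid without acid, strong base or Pd(0), so the three epoxides, acetate, epoxyangelate and methylene lactone are left intact.

## Compound list

1 | (Z)‑3‑methylpent‑2‑en‑4‑yn‑1‑ol | C#C/C(C)=C\CO | starting material
2 | bromoethene (vinyl bromide) | C=CBr | starting material
3 | (2Z)‑3‑methylhepta‑2,6‑dien‑4‑yn‑1‑ol | C=CC#C/C(C)=C\CO | intermediate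
4 | (2Z)‑3‑methylhepta‑2,6‑dien‑4‑ynal | C=CC#C/C(C)=C\C=O | intermediate
5 | tert‑butyldimethyl(prop‑2‑yn‑1‑yloxy)silane | C#CCO[Si](C)(C)C(C)(C)C | starting material
6 | methyl 4‑[(tert‑butyldimethylsilyl)oxy]but‑2‑ynoate | COC(=O)C#CCO[Si](C)(C)C(C)(C)C | intermediate
7 | 2‑(iodomethyl)‑4,4,5,5‑tetramethyl‑1,3,2‑dioxaborolane | ICB1OC(C)(C)C(C)(C)O1 | starting material
8 | methyl (2Z)‑4‑[(tert‑butyldimethylsilyl)oxy]‑2‑[(pinacolboryl)methyl]but‑2‑enoate | COC(=O)/C(CB1OC(C)(C)C(C)(C)O1)=C\CO[Si](C)(C)C(C)(C)C | intermediate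
9 | methyl (3R,4R,5Z)‑3‑(TBSO‑methyl)‑4‑hydroxy‑6‑methyl‑2‑methylidenedeca‑5,9‑dien‑7‑ynoate | C=C(C(=O)OC)[C@H](CO[Si](C)(C)C(C)(C)C)[C@H](O)/C=C(C)\C#CC=C | intermediate
10 | methyl (3R,4R,5Z,7Z)‑3‑(TBSO‑methyl)‑4‑hydroxy‑6‑methyl‑2‑methylidenedeca‑5,7,9‑trienoate | C=C(C(=O)OC)[C@H](CO[Si](C)(C)C(C)(C)C)[C@H](O)/C=C(C)\C=C/C=C | intermediate
11 | 4,5‑epoxy trans‑α‑methylene‑γ‑lactone with (Z)‑butadienyl and CH2OTBS arms | C=C1C(=O)O[C@@H]([C@H]1CO[Si](C)(C)C(C)(C)C)[C@H]1O[C@@]1(C)/C=C\C=C | intermediate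
12 | 2,3:4,5‑bis‑epoxide (vinyl at C2), C8 silyl ether | C=C1C(=O)O[C@@H]([C@H]1CO[Si](C)(C)C(C)(C)C)[C@H]1O[C@@]1(C)[C@@H]1O[C@@H]1C=C | intermediate
13 | bis‑epoxy lactone C8 primary alcohol | C=C1C(=O)O[C@@H]([C@H]1CO)[C@H]1O[C@@]1(C)[C@@H]1O[C@@H]1C=C | intermediate
14 | bis‑epoxy lactone C8 aldehyde | C=C1C(=O)O[C@@H]([C@H]1C=O)[C@H]1O[C@@]1(C)[C@@H]1O[C@@H]1C=C | intermediate
15 | 2‑(trimethylsilyl)ethanol | C[Si](C)(C)CCO | starting material
16 | propanoyl chloride | CCC(=O)Cl | starting material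
17 | 2‑(trimethylsilyl)ethyl propanoate | CCC(=O)OCC[Si](C)(C)C | intermediate
18 | 2,2,2‑trifluoroethyl formate | O=COCC(F)(F)F | starting material
19 | 2‑(trimethylsilyl)ethyl (2E)‑3‑acetoxy‑2‑methylprop‑2‑enoate | CC(=O)O/C=C(\C)C(=O)OCC[Si](C)(C)C | intermediate
20 | 2‑(trimethylsilyl)ethyl (2Z)‑3‑acetoxy‑2‑(bromomethyl)prop‑2‑enoate | CC(=O)O/C=C(\CBr)C(=O)OCC[Si](C)(C)C | intermediate
21 | C8‑hydroxy, C9‑acetoxy, C10‑methylene TMSE ester (8S,9S) | C=C1C(=O)O[C@@H]([C@H]1[C@H](O)[C@@H](OC(C)=O)C(=C)C(=O)OCC[Si](C)(C)C)[C@H]1O[C@@]1(C)[C@@H]1O[C@@H]1C=C | intermediate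
22 | methyl angelate, methyl (2Z)‑2‑methylbut‑2‑enoate | C/C=C(/C)C(=O)OC | starting material
23 | (2Z)‑2‑methylbut‑2‑en‑1‑ol | C/C=C(/C)CO | intermediate
24 | [(2S,3R)‑2,3‑dimethyloxiran‑2‑yl]methanol | OC[C@]1(C)O[C@@H]1C | intermediate
25 | (2R,3R)‑2,3‑dimethyloxirane‑2‑carboxylic acid | OC(=O)[C@]1(C)O[C@@H]1C | intermediate
26 | RCM diene (8‑O‑epoxyangeloyl, 9‑OAc, TMSE ester; all ring and side‑chain centres as in target) | C=C1C(=O)O[C@@H]([C@H]1[C@H](OC(=O)[C@]1(C)O[C@@H]1C)[C@@H](OC(C)=O)C(=C)C(=O)OCC[Si](C)(C)C)[C@H]1O[C@@]1(C)[C@@H]1O[C@@H]1C=C | intermediate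
27 | 2‑(trimethylsilyl)ethyl ester of the target | C=C1C(=O)O[C@H]2[C@H]1[C@H](OC(=O)[C@]1(C)O[C@@H]1C)[C@@H](OC(C)=O)/C(C(=O)OCC[Si](C)(C)C)=C\[C@H]1O[C@H]1[C@]1(C)O[C@H]21 | intermediate
28 | target | C=C1C(=O)O[C@H]2[C@H]1[C@H](OC(=O)[C@]1(C)O[C@@H]1C)[C@@H](OC(C)=O)/C(C(=O)O)=C\[C@H]1O[C@H]1[C@]1(C)O[C@H]21 | target

## Step count and risk

Total steps: 20. Longest linear sequence: 12 (Steps 1, 2, 5, 6, 7, 8, 9, 10, 14, 18, 19, 20).

Steps most likely to fail:

1. **Step 5 (proposed new allylboration).** The deactivated boronate may not turn over, may give low ee, or may lactonise early and lose the directing OH. Fallback: switch from catalyst to auxiliary control. Run the known uncatalysed thermal allylboration (toluene, 80–110 °C) with the same (Z)‑boronate carried as a chiral 8‑phenylmenthyl ester; the chair still gives 6,7‑anti and the auxiliary leaves on lactonisation. The 4,5‑epoxide is then installed on the lactone with the fructose‑derived Shi ketone instead of by OH direction.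

2. **Step 14 (indium Barbier at C8).** Aldehyde 14 can epimerise or isomerise at C7, and the C7→C8 facial selectivity and syn selectivity of this reagent are the least secure stereochemical element. Fallback: a catalyst‑controlled order of events. Use the one‑carbon‑longer boronate (γ‑CH2CH2OTBS) so the arm ends as C8H2–C9HO, set C8–O by proline‑catalysed α‑aminoxylation, then set C9 by a β‑isocupreidine‑catalysed Morita–Baylis–Hillman reaction with hexafluoroisopropyl acrylate, followed by the two acylations.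

3. **Step 19 (RCM to the 10‑membered trisubstituted enoate).** Both alkenes are poor partners and dimerisation may win. Fallback: close the ring at C6–C7 instead, by CrCl2‑mediated intramolecular Nozaki–Hiyama (Barbier‑type) allylation of a C6 epoxy‑aldehyde with a C13 allylic bromide, the established macrocyclisation for 4,5‑epoxy germacranolides, after joining the fragments at C1=C10 by Horner–Wadsworth–Emmons olefination.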